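Start from the leftover. In the teal run 0.80 M of starting material met 0.40 M of reagent, so if each reagent takes one starting material, 0.400 M of starting material stays over once the reagent is used. That gives a bench rule: the reagent is the limiting reagent, and you expect first product to stop at the reagent ceiling Y, the reagent charged divided by the starting material charged, here 50.0 % of the starting material.

all flasks: starting material 0.80 M
- teal: reagent 0.40 M; the very flask that is asked about, followed so far
- amber: reagent 0.80 M; run made earlier
- flask: reagent 0.400 M; time 10 h

teal run (percent of the starting material charged)

| time / min | first product / % | bis adduct / % |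
|---|---|---|
| 5.00 | 28.2 | 4.3 |
| 15.0 | 43.5 | 0 |
| 25.0 | 46.3 | 0.6 |
| 40.0 | 50.4 | 0.3 |
| 60.0 | 48.7 | 0 |
| 80.0 | 50.1 | 2.8 |

amber run (percent of the starting material charged)

| time / h | first product / % | bis adduct / % |
|---|---|---|
| 0.500 | 83.6 | 1.0 |
| 1.00 | 90.6 | 0.6 |
| 1.50 | 91.7 | 0.9 |
| 2.50 | 93.7 | 0 |
| 4.00 | 95.1 | 1.1 |
| 8.00 | 95.7 | 0 |

(standard deviation of a reading: 1 percentage point)

- the numbers in the tables scatter by 1 percentage point (one standard deviation)

- equivalents of reagent to starting material, everything else as given, that leave most first product at 10 h
- the amount of first product then, in percent of the starting material charged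
- the amount of first product with the amounts as given

The late teal readings sit on Y: first product reads 50.4 % at 40.0 min and 50.1 % at 80.0 min, flat within the scatter of 1 percentage point, though that last time is short against the 10 h asked about. Still, for the asked flask I commit to about Y.

The border shows in the amber run. There the ratio of charges makes Y 100 %, yet the last reading is 95.7 % at 8.00 h, which is 4.3 points short, against a scatter of 1 point. So the rule holds in the teal run, at a ratio of 0.500, and falls short in the amber run, at a ratio of 1.00. I would therefore put the best recipe close to 1.00 equivalent, with about the amber reading as its yield.

The forecast gives 49.5 % for the asked flask, close to my Y of 50.0 %, but differs from me on the recipe: it names 1.2 equiv and 97 %, reasoning that a “modest reagent excess should push conversion further”.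

The flask gives 49.4 %, and the best recipe is 1.03 equiv, leaving 96.4 %, fewer equivalents than the forecast named. At 10.0 h the flask holds 0 % of its reagent and 50 % of its starting material, and Y stands 0.60 points above the answer.

    starting material + reagent → first product + released group (k = 0.00530 M⁻¹ s⁻¹)
    reagent + first product ⇌ bis adduct + released group (K = 0.140, k = 0.00360 M⁻¹ s⁻¹)
    bis adduct → over-reaction product (k = 2.00 × 10⁻⁴ s⁻¹)

In the neighbour charged with 1.4 M of starting material, Y comes to 28.6 %. Computed, that neighbour gives 28.4 %, with 0 % of its reagent left.

Readings and results are simulated for substances that don't exist; scatter was added.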